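**Retrosynthetic overview**
1. Target 37 ⇐ macrocycle 29 by a late endgame: C15 acetate put on and taken off by a lipase, C8 ester from (R)-2-methylbutanoic acid (tiglic acid, Ru-catalysed hydrogenation), acetonide removal, C14 oxidation.
2. Ten-membered ring (third ring, formed last) ⇐ ring-closing metathesis at C1=C10 of diene 24, then α-methylenation (C13).
3. C8–C9 bond with the 9,14-dioxane (second ring, brought in preformed) ⇐ (R)-proline aldol of 2,2-dimethyl-1,3-dioxan-5-one with lactone aldehyde 20; C10=CH2 by Lombardo methylenation.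
4. γ-Lactone (first ring) ⇐ Zn–ProPhenol alkynylation of enal 9 with methyl propiolate (sets C6), Lindlar reduction/lactonisation, anti copper conjugate addition (sets C7).
5. Enal 9 ⇐ prop-2-yn-1-ol by ynoate hydroiodination and Negishi coupling, which fixes the C4=C5 geometry.

Assumption: atoms carry germacrane locants (C1–C10 ring, C12 lactone carbonyl, C13 exocyclic methylene, C14 formyl carbon, C15 hydroxymethyl carbon), descriptors are CIP descriptors of the compound named, and the target read from the SMILES is (1(10)E,4E,6R,7S,8R,9S) with a (2R)-2-methylbutanoate.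

**Step 1**
Reactants: 1 prop-2-yn-1-ol
Product: 2 tert-butyl(diphenyl)(prop-2-yn-1-yloxy)silane
Conditions: TBDPSCl, imidazole, CH2Cl2, 0 °C to rt
Reagents that add atoms: tert-butyl(chloro)diphenylsilane, CC(C)(C)[Si](Cl)(c1ccccc1)c1ccccc1
Why: Imidazole-promoted silylation masks the future C15 hydroxyl as a silyl ether that survives the acid, hydride, organometallic and enolate steps ahead, and no stereocenter is formed.

**Step 2**
Reactants: 2 tert-butyl(diphenyl)(prop-2-yn-1-yloxy)silane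
Product: 4 ethyl 4-{[tert-butyl(diphenyl)silyl]oxy}but-2-ynoate, via lithium acetylide 3 (not isolated)
Conditions: n-BuLi, THF, −78 °C; ClCO2Et, −78 °C to 0 °C
Reagents that add atoms: ethyl chloroformate, CCOC(=O)Cl
Why: Deprotonation of the terminal alkyne and C-acylation of the acetylide with a chloroformate is a standard ynoate synthesis that creates no stereocenter.

**Step 3**
Reactants: 4 ethyl 4-{[tert-butyl(diphenyl)silyl]oxy}but-2-ynoate
Product: 5 ethyl (2Z)-4-{[tert-butyl(diphenyl)silyl]oxy}-3-iodobut-2-enoate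
Conditions: NaI, AcOH, 70 °C
Reagents that add atoms: sodium iodide, [Na+].[I-]
Why: Conjugate hydroiodination of the ynoate is an anti addition of HI that puts iodine cis to the ester, so the C4=C5 geometry is fixed before any stereocenter exists.

**Step 4**
Reactants: 5 ethyl (2Z)-4-{[tert-butyl(diphenyl)silyl]oxy}-3-iodobut-2-enoate; 6 but-3-en-1-ylzinc bromide
Product: 7 ethyl (2E)-3-({[tert-butyl(diphenyl)silyl]oxy}methyl)hepta-2,6-dienoate
Conditions: Pd(PPh3)4 (5 mol %), THF, rt to 45 °C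
Reagents that add atoms: none
Why: Negishi cross-coupling at zerovalent palladium replaces iodine by the butenyl chain with retention of alkene geometry, so the future C6 carbon ends cis to C3 and trans to C15.

**Step 5**
Reactants: 7 ethyl (2E)-3-({[tert-butyl(diphenyl)silyl]oxy}methyl)hepta-2,6-dienoate
Product: 8 (2E)-3-({[tert-butyl(diphenyl)silyl]oxy}methyl)hepta-2,6-dien-1-ol
Conditions: i-Bu2AlH (2.2 equiv), CH2Cl2, −78 °C
Reagents that add atoms: none
Why: Low-temperature DIBAL reduction of the conjugated ester is a clean 1,2-reduction that leaves both alkenes and the silyl ether untouched.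

**Step 6**
Reactants: 8 (2E)-3-({[tert-butyl(diphenyl)silyl]oxy}methyl)hepta-2,6-dien-1-ol
Product: 9 (2E)-3-({[tert-butyl(diphenyl)silyl]oxy}methyl)hepta-2,6-dienal
Conditions: MnO2, CH2Cl2, rt
Reagents that add atoms: none
Why: Allylic oxidation with MnO2 is selective for the allylic alcohol and gives the enal without E/Z isomerisation.

**Step 7**
Reactants: 9 (2E)-3-({[tert-butyl(diphenyl)silyl]oxy}methyl)hepta-2,6-dienal; 10 methyl prop-2-ynoate
Product: 12 methyl (4R,5E)-6-({[tert-butyl(diphenyl)silyl]oxy}methyl)-4-hydroxydeca-5,9-dien-2-ynoate, via methylzinc acetylide 11 (not isolated)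
Conditions: Me2Zn (3 equiv), (S,S)-ProPhenol (20 mol %), Ph3P=O (40 mol %), toluene, 4 °C
Reagents that add atoms: none
Why: The Trost zinc–ProPhenol asymmetric alkynylation delivers the propiolate acetylide to one face of the enal and sets C6 as R, the first stereocenter, with the ligand sense assigned by analogy and to be confirmed by Mosher ester analysis (the antipodal ligand is used if it proves opposite).

**Step 8**
Reactants: 12 methyl (4R,5E)-6-({[tert-butyl(diphenyl)silyl]oxy}methyl)-4-hydroxydeca-5,9-dien-2-ynoate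
Product: 14 (5S)-5-[(1E)-2-({[tert-butyl(diphenyl)silyl]oxy}methyl)hexa-1,5-dien-1-yl]furan-2(5H)-one, via Z-hydroxy enoate 13 (not isolated)
Conditions: H2 (1 atm), Pd/CaCO3 poisoned with Pb(OAc)2 (Lindlar catalyst), quinoline, EtOAc, rt; then PPTS (cat.), CH2Cl2, rt
Reagents that add atoms: none
Why: Lindlar semihydrogenation gives the Z-enoate, whose cis-disposed hydroxyl and ester lactonise to the butenolide while C6 is untouched (the descriptor changes only through CIP priorities).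

**Step 9**
Reactants: 14 (5S)-5-[(1E)-2-({[tert-butyl(diphenyl)silyl]oxy}methyl)hexa-1,5-dien-1-yl]furan-2(5H)-one; 15 (chloromethyl)dimethyl(propan-2-yloxy)silane
Product: 18 (4S,5R)-5-[(1E)-2-({[tert-butyl(diphenyl)silyl]oxy}methyl)hexa-1,5-dien-1-yl]-4-{[dimethyl(propan-2-yloxy)silyl]methyl}oxolan-2-one, via Grignard reagent 16 (not isolated), via silyl ketene acetal 17 (not isolated)
Conditions: 15, Mg, THF, rt; then CuI (10 mol %), TMSCl, 14, THF, −78 °C; aq. NH4Cl
Reagents that add atoms: none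
Why: Copper-catalysed, TMSCl-accelerated conjugate addition of Tamao's silylmethyl Grignard reagent occurs anti to the C6 side chain, so C7 is set trans to C6 under substrate control.

**Step 10**
Reactants: 18 (4S,5R)-5-[(1E)-2-({[tert-butyl(diphenyl)silyl]oxy}methyl)hexa-1,5-dien-1-yl]-4-{[dimethyl(propan-2-yloxy)silyl]methyl}oxolan-2-one
Product: 19 (4R,5R)-5-[(1E)-2-({[tert-butyl(diphenyl)silyl]oxy}methyl)hexa-1,5-dien-1-yl]-4-(hydroxymethyl)oxolan-2-one
Conditions: H2O2 (30 %), KF, KHCO3, THF/MeOH, rt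
Reagents that add atoms: hydrogen peroxide, OO
Why: Tamao–Fleming oxidation turns the C–Si bond into C–OH under weakly basic conditions that leave the lactone, the alkenes and the TBDPS ether intact, and no stereocenter is affected.

**Step 11**
Reactants: 19 (4R,5R)-5-[(1E)-2-({[tert-butyl(diphenyl)silyl]oxy}methyl)hexa-1,5-dien-1-yl]-4-(hydroxymethyl)oxolan-2-one
Product: 20 (2R,3S)-2-[(1E)-2-({[tert-butyl(diphenyl)silyl]oxy}methyl)hexa-1,5-dien-1-yl]-5-oxooxolane-3-carbaldehyde
Conditions: Dess–Martin periodinane, CH2Cl2, 0 °C to rt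
Reagents that add atoms: none
Why: Dess–Martin oxidation gives the α-branched aldehyde under near-neutral conditions, and the trans arrangement at C7 is the thermodynamic one, so epimerisation cannot erode it.

**Step 12**
Reactants: 20 (2R,3S)-2-[(1E)-2-({[tert-butyl(diphenyl)silyl]oxy}methyl)hexa-1,5-dien-1-yl]-5-oxooxolane-3-carbaldehyde; 21 2,2-dimethyl-1,3-dioxan-5-one
Product: 22 (4R)-4-[(R)-hydroxy{(2R,3R)-2-[(1E)-2-({[tert-butyl(diphenyl)silyl]oxy}methyl)hexa-1,5-dien-1-yl]-5-oxooxolan-3-yl}methyl]-2,2-dimethyl-1,3-dioxan-5-one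
Conditions: (R)-proline (30 mol %), 21 (3 equiv), DMF, 4 °C
Reagents that add atoms: none
Why: In this proline-catalysed direct aldol (dioxanone aldol, Houk–List transition state) the (R)-proline enamine of 21 gives the anti aldol and sets C8 and C9 (both R in this compound) under catalyst control, reinforced by the Felkin–Anh preference of the α-branched aldehyde.

**Step 13**
Reactants: 22 (4R)-4-[(R)-hydroxy{(2R,3R)-2-[(1E)-2-({[tert-butyl(diphenyl)silyl]oxy}methyl)hexa-1,5-dien-1-yl]-5-oxooxolan-3-yl}methyl]-2,2-dimethyl-1,3-dioxan-5-one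
Product: 23 (4R)-4-[(R)-{(2R,3S)-2-[(1E)-2-({[tert-butyl(diphenyl)silyl]oxy}methyl)hexa-1,5-dien-1-yl]-5-oxooxolan-3-yl}(triethylsilyloxy)methyl]-2,2-dimethyl-1,3-dioxan-5-one
Conditions: TESOTf, 2,6-lutidine, CH2Cl2, −78 °C
Reagents that add atoms: triethylsilyl trifluoromethanesulfonate, CC[Si](CC)(CC)OS(=O)(=O)C(F)(F)F
Why: Low-temperature silylation protects the C8 hydroxyl before retro-aldol cleavage or translactonisation can intervene, and no stereocenter changes.

**Step 14**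
Reactants: 23 (4R)-4-[(R)-{(2R,3S)-2-[(1E)-2-({[tert-butyl(diphenyl)silyl]oxy}methyl)hexa-1,5-dien-1-yl]-5-oxooxolan-3-yl}(triethylsilyloxy)methyl]-2,2-dimethyl-1,3-dioxan-5-one
Product: 24 (4S,5R)-5-[(1E)-2-({[tert-butyl(diphenyl)silyl]oxy}methyl)hexa-1,5-dien-1-yl]-4-{(R)-[(4S)-2,2-dimethyl-5-methylidene-1,3-dioxan-4-yl](triethylsilyloxy)methyl}oxolan-2-one
Conditions: Zn, CH2Br2, TiCl4, THF/CH2Cl2, 0 °C to rt
Reagents that add atoms: dibromomethane, BrCBr
Why: Takai–Lombardo methylenation is non-basic and selective for ketones over lactones, so C10=O becomes C10=CH2 without epimerising C9 or eliminating the β-silyloxy group.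

**Step 15**
Reactants: 24 (4S,5R)-5-[(1E)-2-({[tert-butyl(diphenyl)silyl]oxy}methyl)hexa-1,5-dien-1-yl]-4-{(R)-[(4S)-2,2-dimethyl-5-methylidene-1,3-dioxan-4-yl](triethylsilyloxy)methyl}oxolan-2-one
Product: 25 (1(10)Z,4E,6R,7S,8R,9S)-15-{[tert-butyl(diphenyl)silyl]oxy}-9,14-(propane-2,2-diyldioxy)-8-(triethylsilyloxy)-13-norgermacra-1(10),4-dien-12,6-olide
Conditions: second-generation Hoveyda–Grubbs catalyst RuCl2(H2IMes)(=CH-C6H4-2-OiPr) (15 mol %), toluene (1 mM), 80 °C
Reagents that add atoms: none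
Why: Ring-closing metathesis between the C1 vinyl group and the 1,1-disubstituted C10 methylene closes the ten-membered ring, which accommodates only the ring-cis trisubstituted alkene, and loss of ethene drives it.

**Step 16**
Reactants: 25 (1(10)Z,4E,6R,7S,8R,9S)-15-{[tert-butyl(diphenyl)silyl]oxy}-9,14-(propane-2,2-diyldioxy)-8-(triethylsilyloxy)-13-norgermacra-1(10),4-dien-12,6-olide
Product: 29 (1(10)Z,4E,6R,7S,8R,9S)-15-{[tert-butyl(diphenyl)silyl]oxy}-9,14-(propane-2,2-diyldioxy)-8-(triethylsilyloxy)germacra-1(10),4,11(13)-trien-12,6-olide, via lithium enolate 26 (not isolated), via Mannich base 27 (not isolated), via ammonium iodide 28 (not isolated)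
Conditions: LiN(i-Pr)2, THF, −78 °C; CH2=NMe2+ I−, −78 °C to 0 °C; MeI, THF/MeOH, rt; aq. NaHCO3, CH2Cl2, rt
Reagents that add atoms: Eschenmoser's salt (N,N-dimethylmethaniminium iodide), C=[N+](C)C.[I-]
Why: Aminomethylation of the lactone enolate with Eschenmoser's salt followed by quaternisation and Hofmann-type elimination is the classical α-methylenation, and since C11 ends sp2 its transient configuration is irrelevant.

**Step 17**
Reactants: 29 (1(10)Z,4E,6R,7S,8R,9S)-15-{[tert-butyl(diphenyl)silyl]oxy}-9,14-(propane-2,2-diyldioxy)-8-(triethylsilyloxy)germacra-1(10),4,11(13)-trien-12,6-olide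
Product: 30 (1(10)Z,4E,6R,7R,8R,9S)-8,15-dihydroxy-9,14-(propane-2,2-diyldioxy)germacra-1(10),4,11(13)-trien-12,6-olide
Conditions: HF·pyridine, pyridine, THF, 0 °C to rt
Reagents that add atoms: none
Why: Buffered fluoride desilylation removes both silyl ethers while the acetonide, the α-methylene lactone and the alkenes survive (the C7 descriptor changes only through CIP priorities).

**Step 18**
Reactants: 30 (1(10)Z,4E,6R,7R,8R,9S)-8,15-dihydroxy-9,14-(propane-2,2-diyldioxy)germacra-1(10),4,11(13)-trien-12,6-olide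
Product: 31 (1(10)Z,4E,6R,7R,8R,9S)-15-acetoxy-8-hydroxy-9,14-(propane-2,2-diyldioxy)germacra-1(10),4,11(13)-trien-12,6-olide
Conditions: lipase (immobilised Candida antarctica lipase B), vinyl acetate, MTBE, 30 °C
Reagents that add atoms: vinyl acetate, C=COC(C)=O
Why: Lipase-catalysed irreversible transesterification acetylates only the unhindered primary allylic C15 hydroxyl and leaves the hindered secondary C8 hydroxyl free for the next step.

**Step 19**
Reactants: 32 (2E)-2-methylbut-2-enoic acid (tiglic acid)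
Product: 33 (2R)-2-methylbutanoic acid
Conditions: H2 (4 atm), Ru(OAc)2[(R)-H8-BINAP] (0.5 mol %), MeOH, 20 °C
Reagents that add atoms: none
Why: Noyori–Takaya asymmetric hydrogenation of the α,β-unsaturated acid with the (R)-configured ruthenium diphosphine catalyst sets the side-chain stereocenter as R.

**Step 20**
Reactants: 31 (1(10)Z,4E,6R,7R,8R,9S)-15-acetoxy-8-hydroxy-9,14-(propane-2,2-diyldioxy)germacra-1(10),4,11(13)-trien-12,6-olide; 33 (2R)-2-methylbutanoic acid
Product: 34 (1(10)Z,4E,6R,7S,8R,9S)-15-acetoxy-8-{[(2R)-2-methylbutanoyl]oxy}-9,14-(propane-2,2-diyldioxy)germacra-1(10),4,11(13)-trien-12,6-olide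
Conditions: DCC, DMAP, CH2Cl2, 0 °C to rt
Reagents that add atoms: none
Why: Steglich esterification acylates the C8 hydroxyl without touching any ring stereocenter, and an α-alkyl acid does not racemise under carbodiimide/DMAP activation.

**Step 21**
Reactants: 34 (1(10)Z,4E,6R,7S,8R,9S)-15-acetoxy-8-{[(2R)-2-methylbutanoyl]oxy}-9,14-(propane-2,2-diyldioxy)germacra-1(10),4,11(13)-trien-12,6-olide
Product: 35 (1(10)Z,4E,6R,7S,8R,9S)-15-acetoxy-9,14-dihydroxy-8-{[(2R)-2-methylbutanoyl]oxy}germacra-1(10),4,11(13)-trien-12,6-olide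
Conditions: AcOH/H2O/THF (3:1:1), 40 °C
Reagents that add atoms: none
Why: Mild acid-catalysed acetal hydrolysis frees the 9,14-diol under conditions too weak to cleave the esters or the lactone or to promote acyl migration.

**Step 22**
Reactants: 35 (1(10)Z,4E,6R,7S,8R,9S)-15-acetoxy-9,14-dihydroxy-8-{[(2R)-2-methylbutanoyl]oxy}germacra-1(10),4,11(13)-trien-12,6-olide
Product: 36 (1(10)E,4E,6R,7S,8R,9S)-15-acetoxy-9-hydroxy-8-{[(2R)-2-methylbutanoyl]oxy}-14-oxogermacra-1(10),4,11(13)-trien-12,6-olide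
Conditions: TEMPO (20 mol %), PhI(OAc)2 (1.1 equiv), CH2Cl2, rt
Reagents that add atoms: none
Why: Oxoammonium (TEMPO/PhI(OAc)2) oxidation is selective for the primary allylic C14 alcohol over the secondary C9 alcohol and gives the enal without changing the alkene geometry (the descriptor changes only through CIP priorities).

**Step 23**
Reactants: 36 (1(10)E,4E,6R,7S,8R,9S)-15-acetoxy-9-hydroxy-8-{[(2R)-2-methylbutanoyl]oxy}-14-oxogermacra-1(10),4,11(13)-trien-12,6-olide
Product: 37 (1(10)E,4E,6R,7S,8R,9S)-9,15-dihydroxy-8-{[(2R)-2-methylbutanoyl]oxy}-14-oxogermacra-1(10),4,11(13)-trien-12,6-olide (CNP0331447.12)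
Conditions: lipase (immobilised Candida antarctica lipase B), n-BuOH, MTBE, 30 °C
Reagents that add atoms: none
Why: Lipase-catalysed alcoholysis removes the unhindered primary acetate chemoselectively under neutral conditions, leaving the hindered 2-methylbutanoate, the lactone, the enal and the free C9 hydroxyl untouched where base or fluoride would risk acyl migration and Michael addition.

**Compound list**
1 | prop-2-yn-1-ol | C#CCO | starting material
2 | tert-butyl(diphenyl)(prop-2-yn-1-yloxy)silane | C#CCO[Si](c1ccccc1)(c1ccccc1)C(C)(C)C | intermediate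
3 | (3-{[tert-butyl(diphenyl)silyl]oxy}prop-1-yn-1-yl)lithium | [Li]C#CCO[Si](c1ccccc1)(c1ccccc1)C(C)(C)C | intermediate
4 | ethyl 4-{[tert-butyl(diphenyl)silyl]oxy}but-2-ynoate | CCOC(=O)C#CCO[Si](c1ccccc1)(c1ccccc1)C(C)(C)C | intermediate
5 | ethyl (2Z)-4-{[tert-butyl(diphenyl)silyl]oxy}-3-iodobut-2-enoate | CCOC(=O)/C=C(\I)CO[Si](c1ccccc1)(c1ccccc1)C(C)(C)C | intermediate
6 | but-3-en-1-ylzinc bromide | C=CCC[Zn]Br | starting material
7 | ethyl (2E)-3-({[tert-butyl(diphenyl)silyl]oxy}methyl)hepta-2,6-dienoate | CCOC(=O)/C=C(\CCC=C)CO[Si](c1ccccc1)(c1ccccc1)C(C)(C)C | intermediate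
8 | (2E)-3-({[tert-butyl(diphenyl)silyl]oxy}methyl)hepta-2,6-dien-1-ol | OC/C=C(\CCC=C)CO[Si](c1ccccc1)(c1ccccc1)C(C)(C)C | intermediate
9 | (2E)-3-({[tert-butyl(diphenyl)silyl]oxy}methyl)hepta-2,6-dienal | O=C/C=C(\CCC=C)CO[Si](c1ccccc1)(c1ccccc1)C(C)(C)C | intermediate
10 | methyl prop-2-ynoate | COC(=O)C#C | starting material
11 | methyl 3-(methylzincio)prop-2-ynoate | COC(=O)C#C[Zn]C | intermediate
12 | methyl (4R,5E)-6-({[tert-butyl(diphenyl)silyl]oxy}methyl)-4-hydroxydeca-5,9-dien-2-ynoate | COC(=O)C#C[C@H](O)/C=C(/CO[Si](c1ccccc1)(c1ccccc1)C(C)(C)C)CCC=C | intermediate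
13 | methyl (2Z,4S,5E)-6-({[tert-butyl(diphenyl)silyl]oxy}methyl)-4-hydroxydeca-2,5,9-trienoate | COC(=O)/C=C\[C@H](O)/C=C(/CO[Si](c1ccccc1)(c1ccccc1)C(C)(C)C)CCC=C | intermediate
14 | (5S)-5-[(1E)-2-({[tert-butyl(diphenyl)silyl]oxy}methyl)hexa-1,5-dien-1-yl]furan-2(5H)-one | O=C1C=C[C@@H](/C=C(/CO[Si](c2ccccc2)(c2ccccc2)C(C)(C)C)CCC=C)O1 | intermediate
15 | (chloromethyl)dimethyl(propan-2-yloxy)silane | CC(C)O[Si](C)(C)CCl | starting material
16 | {[dimethyl(propan-2-yloxy)silyl]methyl}magnesium chloride | CC(C)O[Si](C)(C)C[Mg]Cl | intermediate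
17 | trimethylsilyl ketene acetal of 18 (C6 R, C7 S) | C[Si](C)(C)OC1=C[C@H](C[Si](C)(C)OC(C)C)[C@@H](/C=C(/CO[Si](c2ccccc2)(c2ccccc2)C(C)(C)C)CCC=C)O1 | intermediate
18 | (4S,5R)-5-[(1E)-2-({[tert-butyl(diphenyl)silyl]oxy}methyl)hexa-1,5-dien-1-yl]-4-{[dimethyl(propan-2-yloxy)silyl]methyl}oxolan-2-one | O=C1C[C@H](C[Si](C)(C)OC(C)C)[C@@H](/C=C(/CO[Si](c2ccccc2)(c2ccccc2)C(C)(C)C)CCC=C)O1 | intermediate
19 | (4R,5R)-5-[(1E)-2-({[tert-butyl(diphenyl)silyl]oxy}methyl)hexa-1,5-dien-1-yl]-4-(hydroxymethyl)oxolan-2-one | O=C1C[C@H](CO)[C@@H](/C=C(/CO[Si](c2ccccc2)(c2ccccc2)C(C)(C)C)CCC=C)O1 | intermediate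
20 | (2R,3S)-2-[(1E)-2-({[tert-butyl(diphenyl)silyl]oxy}methyl)hexa-1,5-dien-1-yl]-5-oxooxolane-3-carbaldehyde | O=C1C[C@H](C=O)[C@@H](/C=C(/CO[Si](c2ccccc2)(c2ccccc2)C(C)(C)C)CCC=C)O1 | intermediate
21 | 2,2-dimethyl-1,3-dioxan-5-one | CC1(C)OCC(=O)CO1 | starting material
22 | (4R)-4-[(R)-hydroxy{(2R,3R)-2-[(1E)-2-({[tert-butyl(diphenyl)silyl]oxy}methyl)hexa-1,5-dien-1-yl]-5-oxooxolan-3-yl}methyl]-2,2-dimethyl-1,3-dioxan-5-one | O=C1C[C@H]([C@@H](O)[C@H]2OC(C)(C)OCC2=O)[C@@H](/C=C(/CO[Si](c3ccccc3)(c3ccccc3)C(C)(C)C)CCC=C)O1 | intermediate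
23 | (4R)-4-[(R)-{(2R,3S)-2-[(1E)-2-({[tert-butyl(diphenyl)silyl]oxy}methyl)hexa-1,5-dien-1-yl]-5-oxooxolan-3-yl}(triethylsilyloxy)methyl]-2,2-dimethyl-1,3-dioxan-5-one | O=C1C[C@H]([C@@H](O[Si](CC)(CC)CC)[C@H]2OC(C)(C)OCC2=O)[C@@H](/C=C(/CO[Si](c3ccccc3)(c3ccccc3)C(C)(C)C)CCC=C)O1 | intermediate
24 | (4S,5R)-5-[(1E)-2-({[tert-butyl(diphenyl)silyl]oxy}methyl)hexa-1,5-dien-1-yl]-4-{(R)-[(4S)-2,2-dimethyl-5-methylidene-1,3-dioxan-4-yl](triethylsilyloxy)methyl}oxolan-2-one | O=C1C[C@H]([C@@H](O[Si](CC)(CC)CC)[C@H]2OC(C)(C)OCC2=C)[C@@H](/C=C(/CO[Si](c3ccccc3)(c3ccccc3)C(C)(C)C)CCC=C)O1 | intermediate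
25 | (1(10)Z,4E,6R,7S,8R,9S)-15-{[tert-butyl(diphenyl)silyl]oxy}-9,14-(propane-2,2-diyldioxy)-8-(triethylsilyloxy)-13-norgermacra-1(10),4-dien-12,6-olide | C1C(=O)O[C@@H]2/C=C(/CO[Si](c3ccccc3)(c3ccccc3)C(C)(C)C)CC/C=C(/COC(C)(C)O4)[C@H]4[C@H](O[Si](CC)(CC)CC)[C@@H]12 | intermediate
26 | lithium enolate of 25 (C11=C12–OLi) | C1=C(O[Li])O[C@@H]2/C=C(/CO[Si](c3ccccc3)(c3ccccc3)C(C)(C)C)CC/C=C(/COC(C)(C)O4)[C@H]4[C@H](O[Si](CC)(CC)CC)[C@@H]12 | intermediate
27 | 13-(dimethylamino)-11,13-dihydro derivative of 29 (Mannich base; C11 configuration not controlled and lost in the next operation) | CN(C)CC1C(=O)O[C@@H]2/C=C(/CO[Si](c3ccccc3)(c3ccccc3)C(C)(C)C)CC/C=C(/COC(C)(C)O4)[C@H]4[C@H](O[Si](CC)(CC)CC)[C@@H]12 | intermediate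
28 | N-methyl ammonium iodide of 27 (C11 configuration not controlled) | C[N+](C)(C)CC1C(=O)O[C@@H]2/C=C(/CO[Si](c3ccccc3)(c3ccccc3)C(C)(C)C)CC/C=C(/COC(C)(C)O4)[C@H]4[C@H](O[Si](CC)(CC)CC)[C@@H]12.[I-] | intermediate
29 | (1(10)Z,4E,6R,7S,8R,9S)-15-{[tert-butyl(diphenyl)silyl]oxy}-9,14-(propane-2,2-diyldioxy)-8-(triethylsilyloxy)germacra-1(10),4,11(13)-trien-12,6-olide | C=C1C(=O)O[C@@H]2/C=C(/CO[Si](c3ccccc3)(c3ccccc3)C(C)(C)C)CC/C=C(/COC(C)(C)O4)[C@H]4[C@H](O[Si](CC)(CC)CC)[C@@H]12 | intermediate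
30 | (1(10)Z,4E,6R,7R,8R,9S)-8,15-dihydroxy-9,14-(propane-2,2-diyldioxy)germacra-1(10),4,11(13)-trien-12,6-olide | C=C1C(=O)O[C@@H]2/C=C(/CO)CC/C=C(/COC(C)(C)O3)[C@H]3[C@H](O)[C@@H]12 | intermediate
31 | (1(10)Z,4E,6R,7R,8R,9S)-15-acetoxy-8-hydroxy-9,14-(propane-2,2-diyldioxy)germacra-1(10),4,11(13)-trien-12,6-olide | C=C1C(=O)O[C@@H]2/C=C(/COC(C)=O)CC/C=C(/COC(C)(C)O3)[C@H]3[C@H](O)[C@@H]12 | intermediate
32 | (2E)-2-methylbut-2-enoic acid (tiglic acid) | C/C=C(\C)C(=O)O | starting material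
33 | (2R)-2-methylbutanoic acid | CC[C@@H](C)C(=O)O | intermediate
34 | (1(10)Z,4E,6R,7S,8R,9S)-15-acetoxy-8-{[(2R)-2-methylbutanoyl]oxy}-9,14-(propane-2,2-diyldioxy)germacra-1(10),4,11(13)-trien-12,6-olide | C=C1C(=O)O[C@@H]2/C=C(/COC(C)=O)CC/C=C(/COC(C)(C)O3)[C@H]3[C@H](OC(=O)[C@H](C)CC)[C@@H]12 | intermediate
35 | (1(10)Z,4E,6R,7S,8R,9S)-15-acetoxy-9,14-dihydroxy-8-{[(2R)-2-methylbutanoyl]oxy}germacra-1(10),4,11(13)-trien-12,6-olide | C=C1C(=O)O[C@@H]2/C=C(/COC(C)=O)CC/C=C(/CO)[C@H](O)[C@H](OC(=O)[C@H](C)CC)[C@@H]12 | intermediate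
36 | (1(10)E,4E,6R,7S,8R,9S)-15-acetoxy-9-hydroxy-8-{[(2R)-2-methylbutanoyl]oxy}-14-oxogermacra-1(10),4,11(13)-trien-12,6-olide | C=C1C(=O)O[C@@H]2/C=C(/COC(C)=O)CC/C=C(/C=O)[C@H](O)[C@H](OC(=O)[C@H](C)CC)[C@@H]12 | intermediate
37 | (1(10)E,4E,6R,7S,8R,9S)-9,15-dihydroxy-8-{[(2R)-2-methylbutanoyl]oxy}-14-oxogermacra-1(10),4,11(13)-trien-12,6-olide (CNP0331447.12) | C=C1C(=O)O[C@@H]2/C=C(/CO)CC/C=C(/C=O)[C@H](O)[C@H](OC(=O)[C@H](C)CC)[C@@H]12 | target

**Totals**
Total step count: 23. Longest linear sequence: 22 steps (steps 1–18 and 20–23, from prop-2-yn-1-ol); step 19 is a one-step side branch.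

**Three steps most likely to fail**

Step 15 (ring-closing metathesis). A ten-membered ring must close onto a hindered 1,1-disubstituted alkene held on the dioxane ring, so initiation at that site and oligomerisation are real concerns. The fallback is a relay ring-closing metathesis that sets out from ketone 23 and comes back at macrocycle 25. Wittig reaction of 23 with hex-5-en-1-ylidene(triphenyl)phosphorane (from the phosphonium bromide and KN(SiMe3)2, THF, −78 °C to 0 °C) gives the relay triene F4, an E/Z mixture at the new alkene whose geometry is of no consequence because that carbon is excised. With the second-generation Grubbs catalyst RuCl2(H2IMes)(PCy3)(=CHPh) in dilute toluene at 60 °C, ruthenium loads at the unhindered relay terminus and expels cyclopentene. That places the alkylidene directly on C10, and closure on the C1 vinyl group gives 25.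

Step 12 (proline aldol). Aldehyde 20 is hindered and carries the lactone oxygen β to the formyl group, so slow turnover or enamine-triggered β-elimination could compete. The fallback is a stoichiometric, substrate-controlled boron aldol that sets out from 20 and 21 and comes back at 22. Enolisation of 21 with (c-Hex)2BCl and Et3N in Et2O at −78 °C to 0 °C gives the enol borinate F2, which as a ring-locked E-enolate reacts with 20 at −78 °C through a chair transition state. Attack on the Felkin–Anh face of 20 gives the anti aldol as its boron aldolate F3, and a pH 7 buffer/MeOH/H2O2 work-up releases 22.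

Step 9 (conjugate addition). The 5-alkenyl butenolide 14 has an acidic, allylic C6–H and an allylic lactone C–O bond, so deprotonation or SN2′ opening could compete with 1,4-addition. The fallback is a radical Giese addition under neutral conditions that sets out from 14 and comes back at aldehyde 20, bypassing steps 10 and 11. Irradiation (390 nm) of 14 in 1,3-dioxolane/MeCN with (n-Bu4N)4[W10O32] (2 mol %) generates the nucleophilic 1,3-dioxolan-2-yl radical, which adds to C7 anti to the C6 side chain to give the trans dioxolanyl lactone F1. Hydrolysis of the acetal with 1 M aq. HCl in THF at rt gives 20.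

**Further compounds**
F1 | step 9 | (4S,5R)-5-[(1E)-2-({[tert-butyl(diphenyl)silyl]oxy}methyl)hexa-1,5-dien-1-yl]-4-(1,3-dioxolan-2-yl)oxolan-2-one | O=C1C[C@H](C2OCCO2)[C@@H](/C=C(/CO[Si](c2ccccc2)(c2ccccc2)C(C)(C)C)CCC=C)O1
F2 | step 12 | dicyclohexyl[(2,2-dimethyl-4H-1,3-dioxin-5-yl)oxy]borane (enol borinate of 21) | CC1(C)OCC(OB(C2CCCCC2)C2CCCCC2)=CO1
F3 | step 12 | O8-dicyclohexylboryl aldolate of 22 | O=C1C[C@H]([C@@H](OB(C2CCCCC2)C2CCCCC2)[C@H]2OC(C)(C)OCC2=O)[C@@H](/C=C(/CO[Si](c3ccccc3)(c3ccccc3)C(C)(C)C)CCC=C)O1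
F4 | step 15 | relay triene: analogue of 24 with C10=CH(CH2)3CH=CH2 in place of C10=CH2 (E/Z mixture at that alkene) | O=C1C[C@H]([C@@H](O[Si](CC)(CC)CC)[C@H]2OC(C)(C)OCC2=CCCCC=C)[C@@H](/C=C(/CO[Si](c3ccccc3)(c3ccccc3)C(C)(C)C)CCC=C)O1
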